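# Target: furanone photocycloaddition and strain-release opening to the oxepane

Atom labels used in the text: the left half carries 1-benzoxepine numbering (O1, C2 … C5a, C6 … C9a), the right half primed naphthalen-2(1H)-one numbering (C1′ … C8a′), and the linker carbons are C1″ (on C6) and C2″ (on C4′).

## Analysis of the target

The target (35) is two bicyclic halves joined by a CH2–CH2 chain: a trans-fused decahydro-1-benzoxepine and a cis-fused hexahydronaphthalen-2(1H)-one. In the left half, ring A is the oxepane O1–C2(Me2)–C3H(OH)–C4H2–C5H2–C5a–C9a and ring B the cyclohexane C5a–C6–C7–C8–C9–C9a; in the right half, ring C is a 3-methyl-4-alkyl cyclohexenone and ring D carries the C5′ gem-dimethyl group and the C8′ methyl carbinol. There are eight stereocentres, five contiguous on the left (C3, C5a, C6, C7, C9a) and three contiguous on the right (C4a′, C8′, C8a′); the two sets are too far apart to control each other, so each half must be made as a single enantiomer. On ring B the C5a methyl, the C7 methyl (1,3-diaxial to it) and the C6 side chain share one face, while H-9a, H-6 and the C7 hydroxyl lie on the other; the C3 hydroxyl is anti to the C5a methyl; on ring D the two ring-fusion hydrogens and the C8′ hydroxyl are cis. Sensitive are the two tertiary alcohols (acid), the enone with its epimerisable vinylogous H-4a′, and the C3 carbinol wedged between a quaternary carbon and a methylene. The hard part is the oxepane: a tertiary ether next to a secondary carbinol, fused trans to a ring whose fusion carbon C5a is quaternary, which direct etherification closes reluctantly. The strategy rests on one observation: O1, C2 (with both methyls), C3 (as ketone), C4 and C9a are the five ring atoms of a 2,2-dimethylfuran-3(2H)-one whose C4=C5 bond (here C4–C9a) has been pulled apart by insertion of C5 and C5a, the two carbons of an alkene.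

## Retrosynthetic reasoning

**35 ← 34 ← 33.** The enone carbonyl C2′ is taken back to an allylic alcohol and all four hydroxyls to silyl ethers. An enone would not survive the carbanion and electron-transfer steps of the fragment union; in the forward direction only the allylic hydroxyl of tetraol 34 has to be oxidised.

**33 ← 32 ← 18 + 31.** The C1″–C2″ bond is cut. It is the only bond whose cleavage gives two halves of similar size, each with its own stereocentres. The polarity is chosen so that the carbon next to the crowded C6 is the nucleophile (α-sulfonyl carbanion of 18) and the unhindered allylic carbon the electrophile (bromide 31); the opposite polarity would need an SN2 reaction beside two quaternary carbons. Forward: alkylation, then reductive loss of the sulfonyl group.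

**18 ← 17 ← 16.** The C3 carbinol is traced to the ketone. The ketone lies between a quaternary carbon and a methylene, which is the pattern on which a chiral oxazaborolidine reduction discriminates best, so C3 is set by the reagent and not by the ring.

**16 ← 14 (through 15).** The C4–C9a bond is re-formed in the retrosynthetic sense. This turns the oxepanone into cyclobutane 14, in which both ether bonds of ring A already exist in a tetrahydrofuranone. The gain is that no C–O bond to the hindered C9a or to C2 has to be made late. The forward reaction must break only the cyclobutane bond that lies between the ether oxygen and the ketone, and must put hydrogen on C9a anti to the C5a methyl.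

**14 ← 13.** The cyclobutane bonds C5a–C9a and C4–C5 are cut, giving furanone 13 with an isopropenyl group on a four-atom tether. This single disconnection supplies ring B, the quaternary C5a, the oxygenated C9a and the two missing carbons of ring A. The forward reaction is the [2+2] photocycloaddition, the key step. The sulfonylmethyl group is already in place on C6, so nothing has to be exchanged on that hindered branch afterwards.

**13 ← 11 (through 12) ← 10 ← 8 + 9.** The furanone is opened to the γ-hydroxy ynone, and the bond between its carbonyl carbon (C9a) and the alkyne is cut to aldehyde 8 and alkynol 9, which brings O1, C2 with its methyls, C3 and C4. The tertiary C7 oxygen has to be silylated beforehand, because a free hydroxyl four atoms from C9a would end as a spiroketal.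

**8 ← 6 (through 7) ← 5 ← 4.** The aldehyde comes from the trisubstituted alkene of 6 by epoxidation and glycol cleavage, in the same operation that raises the sulfide to the sulfone. The sulfide comes from the primary hydroxyl of diol 4.

**4 ← 2 + 3; 2 ← 1.** The C6–C5a bond is cut to epoxy alcohol 2 and alkenyl Grignard reagent 3: opening at the less substituted epoxide carbon with inversion sets C6 relative to C7. Asymmetric epoxidation of 1 fixes the absolute configuration of the whole left half in the first step.

**31 ← 30 ← 29 ← 28 ← 27 ← 26.** Bromide, alcohol, ether and silyl groups are functional-group changes. The C8′ carbinol is derived from the exocyclic alkene of 26 through spiro-epoxide 27. An electrophilic oxygen enters from the convex face of the cis-fused bicycle and so ends cis to the ring-fusion hydrogens; a methyl nucleophile adding to the ketone from the same face would give the wrong epimer.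

**26 ← 25 ← 24.** The C4′–CH2O bond is cut with a 1,3-shift of oxygen (alkylative carbonyl transposition). The enone of 24 has its carbonyl at C4′; adding the oxymethyl carbon there and moving the oxygen to C2′ gives the substitution pattern of ring C.

**24 ← 23 ← 22 ← 21.** Oxidation-level changes: allylic oxygen at C4′, methylenation of the C8′ ketone.

**21 ← 19 + 20.** Diels–Alder disconnection of ring C. The suprafacial addition is the one step in the right half that sets the cis ring fusion kinetically, and the orientation of 20 puts the methyl on C3′.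

## Alternatives that were turned down

**Alternative 1:** Ring A is cut at O1–C2. In the forward step a sulfonic acid lets the free C9a hydroxyl of ring B open a trisubstituted C2–C3 epoxide at its tertiary carbon (7-endo), which gives A1 with the C3 carbinol inherited from the epoxide; ring B is obtained by cutting open a bicyclic enedione.
- For it: every step is of a known type, C3 is set by a reagent-controlled epoxidation, and no photochemistry is needed.
- Against it: the 7-endo closure competes with 6-exo attack at the secondary epoxide carbon and has to form a C–O bond from a hydroxyl beside the quaternary C5a. The ring-B centres C5a, C6 and C7 are set one after another on a long linear path from the enedione.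
- Comparison: on precedent and risk this route is stronger. The chosen strategy offers step economy in its place: ring B, C5a and the two-carbon bridge of ring A arise in one step and no ether bond has to be closed, at the price of an unproven step. The epoxide closure is kept as a fallback.

**Alternative 2:** Ring B is built on the cyclohexenone ketal from which A2 is made. A copper–diphosphine catalyst adds a vinyl nucleophile at C6 (the future linker) and the enolate is alkylated at C5a with a haloacetate (the future ring-A arm), giving A2.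
- For it: two adjacent stereocentres, one quaternary, from one catalytic operation on cheap material, in thermal and scalable chemistry.
- Against it: copper-catalysed asymmetric addition of sp2 Grignard reagents to α-substituted cyclohexenones is weak in enantioselectivity, and alkylating a hindered enolate to a quaternary centre is slow. A2 has neither the C7 methyl carbinol nor the oxepane; the arm must still be lengthened by three carbons, the ether closed, and C3 and C9a set.
- Comparison: in cost and scale of the opening steps it is stronger. The chosen route sets the absolute configuration by an epoxidation of well-understood reliability and solves the part that A2 leaves open, the oxepane.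

**Alternative 3:** This disconnects the right half. A protonated chiral oxazaborolidine promotes an intramolecular Diels–Alder reaction of a 1-silyloxy diene with a tethered vinyl ketone, forming C4a′–C8a′ and C1′–C2′ and closing rings C and D together to A3.
- For it: cis fusion, both rings and the absolute configuration come from one step. The tether enforces the orientation of ring C (carbonyl-side CH2 on C8a′) that an intermolecular cycloaddition to a cyclohexenone disfavours electronically, and the C2′ oxygen and the C4′ oxymethyl group arrive in place.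
- Against it: the key step does nothing for the harder left half. It needs a geometrically defined silyloxy trienone assembled linearly, and the C8′ carbinol still has to be made from the ketone against the facial preference.
- Comparison: for rings C and D it is probably stronger than the intermolecular Diels–Alder and transposition sequence used here, which has to add a carbon and move an oxygen. The chosen strategy puts its one bold step where the alternatives have only long conventional sequences, the oxepane half, and keeps the right half as a convergent branch from two commercial compounds, 19 and 20.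

Key step: step 9

Remark on the chemistry 1: carbinol centres that are later oxidised or removed (C5 of 10, C5 of 22, C1 of 23 and 25, the sulfonyl-bearing carbon of 32) are taken as formed without control; 28–34 are drawn with the C2′ configuration expected from hydride attack on the convex face.

Remark on the chemistry 2: the sense of induction in step 13 is assumed to follow the model established for 2-cycloalkenones; the mirror-image catalyst is used if it does not.

## Route

Step 1
Reactants: 1 geraniol
Product: 2 [(2S,3S)-3-methyl-3-(4-methylpent-3-en-1-yl)oxiran-2-yl]methanol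
Conditions: Ti(OiPr)4 (5 mol%), L-(+)-diethyl tartrate (6 mol%), t-BuOOH, 4 Å sieves, CH2Cl2, −20 °C
Reagents that add atoms: tert-butyl hydroperoxide, CC(C)(C)OO
Why: Sharpless asymmetric epoxidation of an (E)-trisubstituted allylic alcohol; the L-(+)-tartrate complex gives the (2S,3S)-epoxide, which fixes C7 and the carbon that becomes C6.

Step 2
Reactants: 2 (2S,3S)-epoxy alcohol; 3 isopropenylmagnesium bromide
Product: 4 (2R,3S)-3,7-dimethyl-2-(prop-1-en-2-yl)oct-6-ene-1,3-diol
Conditions: 3 (4 equiv), CuI (10 mol%), THF, −30 → 0 °C; aq. NH4Cl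
Reagents that add atoms: none
Why: Copper-catalysed Grignard opening of a 2,3-epoxy alcohol: the alkenyl group attacks C2, the only epoxide carbon open to SN2 (C3 is fully substituted), with inversion, so C6 is set relative to C7; one equivalent of 3 is spent on the hydroxyl proton.

Step 3
Reactants: 4 (2R,3S)-1,3-diol
Product: 5 (2S,3S)-3,7-dimethyl-1-(phenylsulfanyl)-2-(prop-1-en-2-yl)oct-6-en-3-ol
Conditions: PhSSPh, n-Bu3P, pyridine, rt
Reagents that add atoms: diphenyl disulfide, c1ccc(cc1)SSc1ccccc1
Why: Phosphine–disulfide thioetherification (Hata reaction): only the primary alcohol forms the alkoxyphosphonium ion that thiolate displaces, the tertiary alcohol is inert.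

Step 4
Reactants: 5 hydroxy sulfide
Product: 6 triethyl{[(2S,3S)-3,7-dimethyl-1-(phenylsulfanyl)-2-(prop-1-en-2-yl)oct-6-en-3-yl]oxy}silane
Conditions: Et3SiOTf, 2,6-lutidine, CH2Cl2, −78 → 0 °C
Reagents that add atoms: triethylsilyl trifluoromethanesulfonate, CC[Si](CC)(CC)OS(=O)(=O)C(F)(F)F
Why: Silyl triflate silylation of a hindered tertiary alcohol; the ether keeps this oxygen from forming a lactol or spiroketal once the chain end is a carbonyl group.

Step 5
Reactants: 6 silyl ether sulfide
Product: 8 (4S,5S)-4,6-dimethyl-5-[(phenylsulfonyl)methyl]-4-[(triethylsilyl)oxy]hept-6-enal, via epoxy sulfone 7 (not isolated)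
Conditions: 3-ClC6H4CO3H (3.1 equiv), NaHCO3, CH2Cl2, −20 → 0 °C; then H5IO6, THF/H2O, 0 °C
Reagents that add atoms: 3-chloroperoxybenzoic acid, OOC(=O)c1cccc(Cl)c1
Why: The peracid oxidises sulfur to the sulfone first and then the electron-rich trisubstituted alkene, sparing the hindered 1,1-disubstituted alkene beside the sulfonylmethyl branch; periodic acid opens the epoxide and cleaves the glycol (Malaprade cleavage) to the aldehyde.

Step 6
Reactants: 8 aldehyde; 9 2-methylbut-3-yn-2-ol
Product: 10 (8S,9S)-2,8,10-trimethyl-9-[(phenylsulfonyl)methyl]-8-[(triethylsilyl)oxy]undec-10-en-3-yne-2,5-diol (both C5 epimers)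
Conditions: 9 (2.5 equiv), n-BuLi (5 equiv), THF, −78 → −20 °C; then 8, −78 °C; aq. NH4Cl
Reagents that add atoms: none
Why: 1,2-Addition of the lithium acetylide (dianion of 9) to the aldehyde; the acetylide is too weak a base to deprotonate the sulfone at −78 °C.

Step 7
Reactants: 10 propargylic diol
Product: 11 (8S,9S)-2-hydroxy-2,8,10-trimethyl-9-[(phenylsulfonyl)methyl]-8-[(triethylsilyl)oxy]undec-10-en-3-yn-5-one
Conditions: Dess–Martin periodinane, NaHCO3, CH2Cl2, 0 °C → rt
Reagents that add atoms: none
Why: Dess–Martin oxidation of the secondary propargylic alcohol; the tertiary hydroxyl and the tertiary silyl ether cannot be oxidised.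

Step 8
Reactants: 11 γ-hydroxy ynone
Product: 13 5-{(3S,4S)-3,5-dimethyl-4-[(phenylsulfonyl)methyl]-3-[(triethylsilyl)oxy]hex-5-en-1-yl}-2,2-dimethylfuran-3(2H)-one, via enaminone 12 (not isolated)
Conditions: Et2NH, EtOH, rt; then AcOH/H2O/THF (pH about 4), rt
Reagents that add atoms: none
Why: Classical 3(2H)-furanone synthesis: conjugate addition of the amine to the ynone, hydrolysis of the enaminone to the 1,3-diketone and cyclodehydration by the tertiary hydroxyl; the hindered tertiary silyl ether should survive the weakly acidic medium.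

Step 9
Reactants: 13 furanone with tethered isopropenyl group
Product: 14 (1R,5R,7S,8S,9S)-3,3,7,9-tetramethyl-8-[(phenylsulfonyl)methyl]-9-[(triethylsilyl)oxy]-2-oxatricyclo[5.4.0.0(1,5)]undecan-4-one
Conditions: hν (350 nm), MeCN (0.005 M), Ar, rt
Reagents that add atoms: none
Why: Proposed new method: an intramolecular [2+2] photocycloaddition of a 3(2H)-furanone to an alkene held on a four-atom tether at its C5 has not been shown; the closest known reactions are the intermolecular photocycloadditions of 2,2-dimethyl-3(2H)-furanones with alkenes and the intramolecular enone–alkene and dioxinone–alkene photocycloadditions. Excitation and intersystem crossing give the triplet furanone, whose β-carbon (the future C9a) adds to the internal alkene carbon (the future C5a); the 1,4-biradical (α-keto radical at the future C4, primary radical at the future C5) closes after spin inversion by joining C4 to C5. Ring B closes in the first bond by a 6-exo attack, which is why the straight and not the crossed adduct is expected, since every other first bond would close a seven- or eight-membered ring; the cyclobutane closes by radical recombination and can only be cis-fused to both the furanone ring and ring B. Of the three new stereocentres, C5a is controlled by the existing C6 and C7 centres through a chair-like tether in which the phenylsulfonylmethyl and silyloxy groups are equatorial; the furanone then turns its bulky O–CMe2 flank to the equatorial side and its CH flank to the axial side, and because the alkene CH2 must lie under that CH, the alkene methyl is axial and anti to H-6. C9a and C4 follow from C5a because only the cis ring fusions can form. The step needs straight regiochemistry, secured by the tether length, and attack on one face of the alkene, secured by the two equatorial substituents; the second is the less certain.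

Step 10
Reactants: 14 cyclobutane photoadduct
Product: 16 (5aS,6S,7S,9aS)-2,2,5a,7-tetramethyl-6-[(phenylsulfonyl)methyl]-7-[(triethylsilyl)oxy]octahydro-1-benzoxepin-3(2H)-one, via silyl enol ether 15 (not isolated)
Conditions: Et3SiOTf (0.2 equiv), Et3SiH (3 equiv), CH2Cl2, −78 → −40 °C; then K2CO3, MeOH, 0 °C
Reagents that add atoms: none
Why: Proposed new method: Lewis-acid opening of an alkoxy-substituted cyclobutyl ketone with hydride capture of the oxocarbenium ion has not been shown; the silyl triflate silylates the ketone oxygen, the strained C4–C9a bond between the donor oxygen and the acceptor carbonyl breaks to a cyclic oxocarbenium ion and a silyl enol ether (relief of about 26 kcal/mol of ring strain), the silane delivers hydride to C9a axially and anti to the axial C5a methyl to give the trans fusion and releases the silyl cation that carries the chain, and methanolysis frees the ketone; a silyl triflate is used rather than a boron Lewis acid so that the tertiary silyl ether is not cleaved; closest known are the retro-aldol step of the de Mayo reaction, Lewis-acid opening of donor–acceptor cyclobutanes and silane reduction of cyclic oxocarbenium ions.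

Step 11
Reactants: 16 oxepanone
Product: 17 (3S,5aS,6S,7S,9aS)-2,2,5a,7-tetramethyl-6-[(phenylsulfonyl)methyl]-7-[(triethylsilyl)oxy]decahydro-1-benzoxepin-3-ol
Conditions: (R)-1-methyl-3,3-diphenyltetrahydro-1H,3H-pyrrolo[1,2-c][1,3,2]oxazaborole (0.5 equiv), BH3·SMe2, THF, −20 °C; MeOH
Reagents that add atoms: none
Why: Corey–Bakshi–Shibata reduction: the ketone has a quaternary carbon on one side and a methylene on the other, the pattern the oxazaborolidine differentiates best, and the (R)-catalyst places hydride on the face that gives the (3S)-alcohol whatever the small bias of the seven-membered ring.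

Step 12
Reactants: 17 (3S)-alcohol
Product: 18 (3S,5aS,6S,7S,9aS)-2,2,5a,7-tetramethyl-6-[(phenylsulfonyl)methyl]-3,7-bis[(triethylsilyl)oxy]decahydro-1-benzoxepine
Conditions: Et3SiOTf, 2,6-lutidine, CH2Cl2, 0 °C
Reagents that add atoms: triethylsilyl trifluoromethanesulfonate, CC[Si](CC)(CC)OS(=O)(=O)C(F)(F)F
Why: Silylation of the hindered secondary alcohol so that the sulfonyl carbanion of step 24 is not quenched; both silyl groups are of the same kind and leave together at the end.

Step 13
Reactants: 19 4,4-dimethylcyclohex-2-en-1-one; 20 isoprene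
Product: 21 (4aR,8aS)-4,4,6-trimethyl-3,4,4a,5,8,8a-hexahydronaphthalen-1(2H)-one
Conditions: (S)-3,3-diphenyl-1-(o-tolyl)tetrahydro-1H,3H-pyrrolo[1,2-c][1,3,2]oxazaborole (20 mol%), Tf2NH (18 mol%), 20 (5 equiv), CH2Cl2, −20 °C → rt
Reagents that add atoms: none
Why: Catalytic enantioselective Diels–Alder reaction of a 2-cycloalkenone under chiral oxazaborolidinium activation: suprafacial addition fixes the cis ring fusion (C4a′, C8a′), the diene terminus next to the methyl-bearing carbon bonds to the enone β-carbon (the "para" adduct, methyl on C3′), and the catalyst shields one face of the enone.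

Step 14
Reactants: 21 cis-octalone
Product: 22 (4aR,8aS)-5-hydroxy-4,4,6-trimethyl-3,4,4a,5,8,8a-hexahydronaphthalen-1(2H)-one (both C5 epimers)
Conditions: SeO2 (0.5 equiv), t-BuOOH (2 equiv), CH2Cl2, rt
Reagents that add atoms: tert-butyl hydroperoxide, CC(C)(C)OO
Why: SeO2 allylic oxidation (ene reaction, then [2,3]-sigmatropic shift): oxygen enters at the ring CH2 on the more substituted alkene carbon (C4′) and the alkene returns to its place; the saturated ketone is left under these mild catalytic conditions.

Step 15
Reactants: 22 hydroxy ketone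
Product: 23 (4aS,8aR)-2,8,8-trimethyl-5-methylidene-1,4,4a,5,6,7,8,8a-octahydronaphthalen-1-ol (both C1 epimers)
Conditions: Cp2TiMe2 (3 equiv), toluene/THF, 65 °C, dark
Reagents that add atoms: dimethyltitanocene, C[Ti](C)(C1C=CC=C1)C1C=CC=C1
Why: Petasis methylenation: the titanium methylidene is not basic, so the cis ring fusion α to the ketone is not epimerised; the excess allows for the free hydroxyl.

Step 16
Reactants: 23 allylic alcohol
Product: 24 (4aS,8aR)-2,8,8-trimethyl-5-methylidene-4a,5,6,7,8,8a-hexahydronaphthalen-1(4H)-one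
Conditions: MnO2 (activated, excess), CH2Cl2, rt
Reagents that add atoms: none
Why: MnO2 oxidation of a secondary allylic alcohol to the enone under neutral conditions that leave the exocyclic alkene and the ring fusion alone.

Step 17
Reactants: 24 enone
Product: 25 (4aS,8aR)-1-{[(4-methoxybenzyl)oxy]methyl}-2,8,8-trimethyl-5-methylidene-1,4,4a,5,6,7,8,8a-octahydronaphthalen-1-ol (both C1 epimers)
Conditions: Bu3SnCH2OCH2C6H4-4-OMe (2 equiv), n-BuLi (2 equiv), THF, −78 °C; then 24, −78 °C; aq. NH4Cl
Reagents that add atoms: tributyl{[(4-methoxybenzyl)oxy]methyl}stannane, CCCC[Sn](CCCC)(CCCC)COCc1ccc(OC)cc1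
Why: Tin–lithium exchange gives a small, hard alkoxymethyllithium that adds 1,2 to the enone carbonyl at low temperature; the new carbinol centre is removed in the next step.

Step 18
Reactants: 25 tertiary allylic alcohol
Product: 26 (4aR,8aS)-4-{[(4-methoxybenzyl)oxy]methyl}-3,5,5-trimethyl-8-methylidene-4a,5,6,7,8,8a-hexahydronaphthalen-2(1H)-one
Conditions: [pyH][CrO3Cl] (2.5 equiv), 4 Å sieves, CH2Cl2, rt
Reagents that add atoms: pyridinium chlorochromate, [O-][Cr](=O)(=O)Cl.c1cc[nH+]cc1
Why: Babler–Dauben oxidative transposition: the chromate ester of the tertiary allylic alcohol undergoes a [3,3]-shift and is oxidised, which puts the carbonyl at C2′ and the tetrasubstituted alkene at C3′–C4′.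

Step 19
Reactants: 26 enone with exocyclic alkene
Product: 27 (1S,4aR,8aS)-5-{[(4-methoxybenzyl)oxy]methyl}-4,4,6-trimethyl-3,4,4a,8a-tetrahydro-2H-spiro[naphthalene-1,2'-oxiran]-7(8H)-one
Conditions: 3-ClC6H4CO3H (1.2 equiv), NaHCO3, CH2Cl2, 0 °C
Reagents that add atoms: 3-chloroperoxybenzoic acid, OOC(=O)c1cccc(Cl)c1
Why: Peracid epoxidation of the electron-rich exocyclic alkene from the convex face of the cis-fused bicycle, the face of the ring-fusion hydrogens; the enone alkene is electron-poor and does not react.

Step 20
Reactants: 27 spiro-epoxide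
Product: 28 (1S,4aR,7R,8aS)-5-{[(4-methoxybenzyl)oxy]methyl}-1,4,4,6-tetramethyl-1,2,3,4,4a,7,8,8a-octahydronaphthalene-1,7-diol
Conditions: LiAlH4 (3 equiv), THF, 0 °C → rt; H2O, aq. NaOH
Reagents that add atoms: none
Why: Hydride opens the spiro-epoxide at its CH2 group (SN2) to the tertiary carbinol with the hydroxyl cis to the ring-fusion hydrogens (C8′), and reduces the hindered enone 1,2 to the allylic alcohol whose configuration does not matter.

Step 21
Reactants: 28 diol
Product: 29 (1S,4aR,7R,8aS)-5-{[(4-methoxybenzyl)oxy]methyl}-1,4,4,6-tetramethyl-1,7-bis[(triethylsilyl)oxy]-1,2,3,4,4a,7,8,8a-octahydronaphthalene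
Conditions: Et3SiOTf (3 equiv), 2,6-lutidine, CH2Cl2, −78 → 0 °C
Reagents that add atoms: triethylsilyl trifluoromethanesulfonate, CC[Si](CC)(CC)OS(=O)(=O)C(F)(F)F
Why: The silyl triflate silylates the tertiary and the allylic secondary alcohol in one operation; the masked enone and the carbinol are now inert to the carbanion of step 24.

Step 22
Reactants: 29 bis-silyl ether
Product: 30 {(3R,4aS,5S,8aR)-2,5,8,8-tetramethyl-3,5-bis[(triethylsilyl)oxy]-3,4,4a,5,6,7,8,8a-octahydronaphthalen-1-yl}methanol
Conditions: DDQ (1.3 equiv), CH2Cl2/pH 7 buffer, 0 °C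
Reagents that add atoms: none
Why: Oxidative cleavage of the 4-methoxybenzyl ether through its benzylic oxocarbenium ion; buffered, cold conditions keep the silyl ethers.

Step 23
Reactants: 30 allylic alcohol
Product: 31 (3R,4aS,5S,8aR)-1-(bromomethyl)-2,5,8,8-tetramethyl-3,5-bis[(triethylsilyl)oxy]-3,4,4a,5,6,7,8,8a-octahydronaphthalene
Conditions: CBr4, PPh3, 2,6-lutidine, CH2Cl2, −30 °C
Reagents that add atoms: carbon tetrabromide, BrC(Br)(Br)Br
Why: Appel reaction of the primary allylic alcohol under neutral, cold conditions; the bromide is used at once.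

Step 24
Reactants: 18 bis-silylated sulfone; 31 allylic bromide
Product: 32 (3S,5aS,6S,7S,9aS)-2,2,5a,7-tetramethyl-6-{1-(phenylsulfonyl)-2-[(3R,4aS,5S,8aR)-2,5,8,8-tetramethyl-3,5-bis[(triethylsilyl)oxy]-3,4,4a,5,6,7,8,8a-octahydronaphthalen-1-yl]ethyl}-3,7-bis[(triethylsilyl)oxy]decahydro-1-benzoxepine (both epimers at the sulfonyl carbon)
Conditions: 18, n-BuLi (1.05 equiv), THF/HMPA, −78 °C; then 31, −78 → −20 °C
Reagents that add atoms: none
Why: Julia-type alkylation: the α-sulfonyl carbanion displaces the primary allylic bromide by SN2; the polar cosolvent loosens the ion pair of the hindered carbanion.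

Step 25
Reactants: 32 coupled sulfone
Product: 33 (3S,5aS,6S,7S,9aS)-2,2,5a,7-tetramethyl-6-{2-[(3R,4aS,5S,8aR)-2,5,8,8-tetramethyl-3,5-bis[(triethylsilyl)oxy]-3,4,4a,5,6,7,8,8a-octahydronaphthalen-1-yl]ethyl}-3,7-bis[(triethylsilyl)oxy]decahydro-1-benzoxepine
Conditions: Na(Hg) (6% Na), Na2HPO4, MeOH/THF, −20 °C
Reagents that add atoms: none
Why: Reductive desulfonylation by electron transfer, loss of sulfinate and protonation; buffered conditions keep the silyl ethers, and there is no leaving group β to the carbanion.

Step 26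
Reactants: 33 tetrakis-silyl ether
Product: 34 (3S,5aS,6S,7S,9aS)-6-{2-[(3R,4aS,5S,8aR)-3,5-dihydroxy-2,5,8,8-tetramethyl-3,4,4a,5,6,7,8,8a-octahydronaphthalen-1-yl]ethyl}-2,2,5a,7-tetramethyldecahydro-1-benzoxepine-3,7-diol
Conditions: Bu4NF (8 equiv), THF, rt → 50 °C
Reagents that add atoms: none
Why: Fluoride cleaves all four silyl ethers, the tertiary ones on warming; the basic medium avoids ionisation of the allylic alcohol.

Step 27
Reactants: 34 tetraol
Product: 35 (4aR,8S,8aS)-4-{2-[(3S,5aS,6S,7S,9aS)-3,7-dihydroxy-2,2,5a,7-tetramethyldecahydro-1-benzoxepin-6-yl]ethyl}-8-hydroxy-3,5,5,8-tetramethyl-4a,5,6,7,8,8a-hexahydronaphthalen-2(1H)-one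
Conditions: MnO2 (activated, excess), CH2Cl2, rt
Reagents that add atoms: none
Why: MnO2 oxidises only the allylic alcohol; the saturated secondary C3 carbinol and the two tertiary alcohols are untouched.

## Compound list

1 | geraniol, (2E)-3,7-dimethylocta-2,6-dien-1-ol | CC(C)=CCC/C(C)=C/CO | starting material
2 | [(2S,3S)-3-methyl-3-(4-methylpent-3-en-1-yl)oxiran-2-yl]methanol | CC(C)=CCC[C@]1(C)O[C@H]1CO | intermediate
3 | isopropenylmagnesium bromide | CC(=C)[Mg]Br | starting material
4 | (2R,3S)-3,7-dimethyl-2-(prop-1-en-2-yl)oct-6-ene-1,3-diol | CC(C)=CCC[C@](C)(O)[C@@H](CO)C(C)=C | intermediate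
5 | (2S,3S)-3,7-dimethyl-1-(phenylsulfanyl)-2-(prop-1-en-2-yl)oct-6-en-3-ol | CC(C)=CCC[C@](C)(O)[C@@H](CSc1ccccc1)C(C)=C | intermediate
6 | triethyl{[(2S,3S)-3,7-dimethyl-1-(phenylsulfanyl)-2-(prop-1-en-2-yl)oct-6-en-3-yl]oxy}silane | CC(C)=CCC[C@](C)(O[Si](CC)(CC)CC)[C@@H](CSc1ccccc1)C(C)=C | intermediate
7 | {[(3S,4S)-1-(3,3-dimethyloxiran-2-yl)-3,5-dimethyl-4-[(phenylsulfonyl)methyl]hex-5-en-3-yl]oxy}triethylsilane (both oxirane epimers) | CC1(C)OC1CC[C@](C)(O[Si](CC)(CC)CC)[C@@H](CS(=O)(=O)c1ccccc1)C(C)=C | intermediate (not isolated)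
8 | (4S,5S)-4,6-dimethyl-5-[(phenylsulfonyl)methyl]-4-[(triethylsilyl)oxy]hept-6-enal | O=CCC[C@](C)(O[Si](CC)(CC)CC)[C@@H](CS(=O)(=O)c1ccccc1)C(C)=C | intermediate
9 | 2-methylbut-3-yn-2-ol | CC(C)(O)C#C | starting material
10 | (8S,9S)-2,8,10-trimethyl-9-[(phenylsulfonyl)methyl]-8-[(triethylsilyl)oxy]undec-10-en-3-yne-2,5-diol (both C5 epimers) | CC(C)(O)C#CC(O)CC[C@](C)(O[Si](CC)(CC)CC)[C@@H](CS(=O)(=O)c1ccccc1)C(C)=C | intermediate
11 | (8S,9S)-2-hydroxy-2,8,10-trimethyl-9-[(phenylsulfonyl)methyl]-8-[(triethylsilyl)oxy]undec-10-en-3-yn-5-one | CC(C)(O)C#CC(=O)CC[C@](C)(O[Si](CC)(CC)CC)[C@@H](CS(=O)(=O)c1ccccc1)C(C)=C | intermediate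
12 | (8S,9S)-3-(diethylamino)-2-hydroxy-2,8,10-trimethyl-9-[(phenylsulfonyl)methyl]-8-[(triethylsilyl)oxy]undeca-3,10-dien-5-one | CCN(CC)C(=CC(=O)CC[C@](C)(O[Si](CC)(CC)CC)[C@@H](CS(=O)(=O)c1ccccc1)C(C)=C)C(C)(C)O | intermediate (not isolated)
13 | 5-{(3S,4S)-3,5-dimethyl-4-[(phenylsulfonyl)methyl]-3-[(triethylsilyl)oxy]hex-5-en-1-yl}-2,2-dimethylfuran-3(2H)-one | CC1(C)OC(CC[C@](C)(O[Si](CC)(CC)CC)[C@@H](CS(=O)(=O)c2ccccc2)C(C)=C)=CC1=O | intermediate
14 | (1R,5R,7S,8S,9S)-3,3,7,9-tetramethyl-8-[(phenylsulfonyl)methyl]-9-[(triethylsilyl)oxy]-2-oxatricyclo[5.4.0.0(1,5)]undecan-4-one | CC1(C)O[C@@]23CC[C@](C)(O[Si](CC)(CC)CC)[C@@H](CS(=O)(=O)c4ccccc4)[C@]2(C)C[C@H]3C1=O | intermediate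
15 | (5aS,6S,7S,9aS)-2,2,5a,7-tetramethyl-6-[(phenylsulfonyl)methyl]-3,7-bis[(triethylsilyl)oxy]-2,5,5a,6,7,8,9,9a-octahydro-1-benzoxepine | CC1(C)O[C@H]2CC[C@](C)(O[Si](CC)(CC)CC)[C@@H](CS(=O)(=O)c3ccccc3)[C@]2(C)CC=C1O[Si](CC)(CC)CC | intermediate (not isolated)
16 | (5aS,6S,7S,9aS)-2,2,5a,7-tetramethyl-6-[(phenylsulfonyl)methyl]-7-[(triethylsilyl)oxy]octahydro-1-benzoxepin-3(2H)-one | CC1(C)O[C@H]2CC[C@](C)(O[Si](CC)(CC)CC)[C@@H](CS(=O)(=O)c3ccccc3)[C@]2(C)CCC1=O | intermediate
17 | (3S,5aS,6S,7S,9aS)-2,2,5a,7-tetramethyl-6-[(phenylsulfonyl)methyl]-7-[(triethylsilyl)oxy]decahydro-1-benzoxepin-3-ol | CC1(C)O[C@H]2CC[C@](C)(O[Si](CC)(CC)CC)[C@@H](CS(=O)(=O)c3ccccc3)[C@]2(C)CC[C@@H]1O | intermediate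
18 | (3S,5aS,6S,7S,9aS)-2,2,5a,7-tetramethyl-6-[(phenylsulfonyl)methyl]-3,7-bis[(triethylsilyl)oxy]decahydro-1-benzoxepine | CC1(C)O[C@H]2CC[C@](C)(O[Si](CC)(CC)CC)[C@@H](CS(=O)(=O)c3ccccc3)[C@]2(C)CC[C@@H]1O[Si](CC)(CC)CC | intermediate
19 | 4,4-dimethylcyclohex-2-en-1-one | CC1(C)CCC(=O)C=C1 | starting material
20 | isoprene, 2-methylbuta-1,3-diene | CC(=C)C=C | starting material
21 | (4aR,8aS)-4,4,6-trimethyl-3,4,4a,5,8,8a-hexahydronaphthalen-1(2H)-one | CC1=CC[C@@H]2C(=O)CCC(C)(C)[C@@H]2C1 | intermediate
22 | (4aR,8aS)-5-hydroxy-4,4,6-trimethyl-3,4,4a,5,8,8a-hexahydronaphthalen-1(2H)-one (both C5 epimers) | CC1=CC[C@@H]2C(=O)CCC(C)(C)[C@@H]2C1O | intermediate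
23 | (4aS,8aR)-2,8,8-trimethyl-5-methylidene-1,4,4a,5,6,7,8,8a-octahydronaphthalen-1-ol (both C1 epimers) | CC1=CC[C@@H]2C(=C)CCC(C)(C)[C@@H]2C1O | intermediate
24 | (4aS,8aR)-2,8,8-trimethyl-5-methylidene-4a,5,6,7,8,8a-hexahydronaphthalen-1(4H)-one | CC1=CC[C@@H]2C(=C)CCC(C)(C)[C@@H]2C1=O | intermediate
25 | (4aS,8aR)-1-{[(4-methoxybenzyl)oxy]methyl}-2,8,8-trimethyl-5-methylidene-1,4,4a,5,6,7,8,8a-octahydronaphthalen-1-ol (both C1 epimers) | CC1=CC[C@@H]2C(=C)CCC(C)(C)[C@@H]2C1(O)COCc3ccc(OC)cc3 | intermediate
26 | (4aR,8aS)-4-{[(4-methoxybenzyl)oxy]methyl}-3,5,5-trimethyl-8-methylidene-4a,5,6,7,8,8a-hexahydronaphthalen-2(1H)-one | CC1=C(COCc3ccc(OC)cc3)[C@@H]2[C@H](CC1=O)C(=C)CCC2(C)C | intermediate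
27 | (1S,4aR,8aS)-5-{[(4-methoxybenzyl)oxy]methyl}-4,4,6-trimethyl-3,4,4a,8a-tetrahydro-2H-spiro[naphthalene-1,2'-oxiran]-7(8H)-one | CC1=C(COCc3ccc(OC)cc3)[C@@H]2[C@H](CC1=O)[C@@]4(OC4)CCC2(C)C | intermediate
28 | (1S,4aR,7R,8aS)-5-{[(4-methoxybenzyl)oxy]methyl}-1,4,4,6-tetramethyl-1,2,3,4,4a,7,8,8a-octahydronaphthalene-1,7-diol | CC1=C(COCc3ccc(OC)cc3)[C@@H]2[C@H](C[C@H]1O)[C@@](C)(O)CCC2(C)C | intermediate
29 | (1S,4aR,7R,8aS)-5-{[(4-methoxybenzyl)oxy]methyl}-1,4,4,6-tetramethyl-1,7-bis[(triethylsilyl)oxy]-1,2,3,4,4a,7,8,8a-octahydronaphthalene | CC1=C(COCc3ccc(OC)cc3)[C@@H]2[C@H](C[C@H]1O[Si](CC)(CC)CC)[C@@](C)(O[Si](CC)(CC)CC)CCC2(C)C | intermediate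
30 | {(3R,4aS,5S,8aR)-2,5,8,8-tetramethyl-3,5-bis[(triethylsilyl)oxy]-3,4,4a,5,6,7,8,8a-octahydronaphthalen-1-yl}methanol | CC1=C(CO)[C@@H]2[C@H](C[C@H]1O[Si](CC)(CC)CC)[C@@](C)(O[Si](CC)(CC)CC)CCC2(C)C | intermediate
31 | (3R,4aS,5S,8aR)-1-(bromomethyl)-2,5,8,8-tetramethyl-3,5-bis[(triethylsilyl)oxy]-3,4,4a,5,6,7,8,8a-octahydronaphthalene | CC1=C(CBr)[C@@H]2[C@H](C[C@H]1O[Si](CC)(CC)CC)[C@@](C)(O[Si](CC)(CC)CC)CCC2(C)C | intermediate
32 | (3S,5aS,6S,7S,9aS)-2,2,5a,7-tetramethyl-6-{1-(phenylsulfonyl)-2-[(3R,4aS,5S,8aR)-2,5,8,8-tetramethyl-3,5-bis[(triethylsilyl)oxy]-3,4,4a,5,6,7,8,8a-octahydronaphthalen-1-yl]ethyl}-3,7-bis[(triethylsilyl)oxy]decahydro-1-benzoxepine (both epimers at the sulfonyl carbon) | CC1=C(CC([C@H]2[C@]3(C)CC[C@H](O[Si](CC)(CC)CC)C(C)(C)O[C@H]3CC[C@]2(C)O[Si](CC)(CC)CC)S(=O)(=O)c4ccccc4)[C@@H]2[C@H](C[C@H]1O[Si](CC)(CC)CC)[C@@](C)(O[Si](CC)(CC)CC)CCC2(C)C | intermediate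
33 | (3S,5aS,6S,7S,9aS)-2,2,5a,7-tetramethyl-6-{2-[(3R,4aS,5S,8aR)-2,5,8,8-tetramethyl-3,5-bis[(triethylsilyl)oxy]-3,4,4a,5,6,7,8,8a-octahydronaphthalen-1-yl]ethyl}-3,7-bis[(triethylsilyl)oxy]decahydro-1-benzoxepine | CC1=C(CC[C@H]2[C@]3(C)CC[C@H](O[Si](CC)(CC)CC)C(C)(C)O[C@H]3CC[C@]2(C)O[Si](CC)(CC)CC)[C@@H]2[C@H](C[C@H]1O[Si](CC)(CC)CC)[C@@](C)(O[Si](CC)(CC)CC)CCC2(C)C | intermediate
34 | (3S,5aS,6S,7S,9aS)-6-{2-[(3R,4aS,5S,8aR)-3,5-dihydroxy-2,5,8,8-tetramethyl-3,4,4a,5,6,7,8,8a-octahydronaphthalen-1-yl]ethyl}-2,2,5a,7-tetramethyldecahydro-1-benzoxepine-3,7-diol | CC1=C(CC[C@H]2[C@]3(C)CC[C@H](O)C(C)(C)O[C@H]3CC[C@]2(C)O)[C@@H]2[C@H](C[C@H]1O)[C@@](C)(O)CCC2(C)C | intermediate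
35 | (4aR,8S,8aS)-4-{2-[(3S,5aS,6S,7S,9aS)-3,7-dihydroxy-2,2,5a,7-tetramethyldecahydro-1-benzoxepin-6-yl]ethyl}-8-hydroxy-3,5,5,8-tetramethyl-4a,5,6,7,8,8a-hexahydronaphthalen-2(1H)-one | CC1=C(CC[C@H]2[C@]3(C)CC[C@H](O)C(C)(C)O[C@H]3CC[C@]2(C)O)[C@@H]2[C@H](CC1=O)[C@@](C)(O)CCC2(C)C | target

## Step count and least certain steps

Total step count: 27 (steps 1–12 for the left half, steps 13–23 for the right half, steps 24–27 after the union). Longest linear sequence: 16 steps (steps 1–12 and 24–27, from 1).

**Step 10 (proposed new method).** Most likely to go wrong is that the cyclobutane bond does not break under a mild Lewis acid, because the ring-oxygen lone pair overlaps poorly with a bond of its own five-membered ring. Direct reduction of the silylated ketone, or loss of the tertiary silyl ether followed by capture of the oxocarbenium ion by that oxygen, would then compete.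

Fallback from known chemistry, setting out from 14 and returning at 17:
- Baeyer–Villiger oxidation of 14 (3-ClC6H4CO3H, NaHCO3): the oxygen-bearing quaternary carbon migrates, giving the 1,3-dioxan-4-one F1.
- K2CO3 in MeOH opens the lactone, acetone is lost and the freed cyclobutanol undergoes the retro-aldol step of the de Mayo reaction to keto ester F2.
- NaBH4 reduces the ring ketone by axial attack anti to the axial methyl to hydroxy ester F3.
- i-Bu2AlH at −78 °C gives hydroxy aldehyde F4, and isopropylidenetriphenylphosphorane (Wittig reaction) the trisubstituted alkene F5.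
- Shi epoxidation with 1,2:4,5-di-O-isopropylidene-β-L-erythro-2,3-hexodiulo-2,6-pyranose and KHSO5 gives the (S)-epoxide F6.
- Camphor-10-sulfonic acid closes the oxepane by 7-endo opening at the tertiary epoxide carbon to 17.

This route gives up the furanone carbons C2 and its methyls and rebuilds them, which is why it is the fallback and not the plan.

**Step 9 (key step, proposed new method).** Most likely to go wrong is facial selection: the two chair arrangements that place either the alkene methyl or the alkene CH2 over the axial C7 methyl differ little in energy, so the C5a epimer may form as well. Next in likelihood is addition in the crossed sense, because bonding first to the alkene CH2 gives the more stable tertiary radical. Slow bond formation between two fully substituted carbons also leaves time for decay of the triplet.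

Fallback from known chemistry, setting out from 8 and returning at 17:
- NaClO2 oxidation (Pinnick) of 8 to acid F7.
- Coupling with 2,2-dimethyl-1,3-dioxane-4,6-dione (N,N′-dicyclohexylcarbodiimide, 4-(dimethylamino)pyridine) to the acyl derivative F8.
- Heating F8 in toluene with acetone to the 6-substituted 2,2-dimethyl-1,3-dioxin-4-one F9.
- Irradiation at 300 nm: the intramolecular dioxinone–alkene photocycloaddition is established for alkenes tethered at this position, and it gives F1.
- From F1 the route follows the one above (F2, F3, F4, F5, F6) to 17.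

This cures a failure of the furanone chromophore in regiochemistry or efficiency. It does not change the tether, so if the fault is facial selection the same measure is needed in both routes: replacing the two acyclic substituents on C6 and C7 by a cyclic 1,3-diol derivative that locks the chair.

**Step 13.** Most likely to go wrong is low conversion: the β-carbon of 19 is next to the gem-dimethyl group, which makes it a poor partner for a bulky chiral Lewis acid, so the uncatalysed or achiral background reaction would erode the enantiomeric purity, and the cis fusion may epimerise on long exposure to acid.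

Fallback, setting out from 19 and returning at 21:
- Dehydrogenation of 19 with 2-iodoxybenzoic acid to the cross-conjugated dienone F10, a more reactive and symmetrical dienophile.
- Its desymmetrising Diels–Alder reaction with 20 under the same oxazaborolidinium catalysis, giving F11.
- Conjugate reduction of the remaining enone with [(Ph3P)CuH]6 to 21.

**Step 24.** Most likely to go wrong is slow alkylation of a carbanion flanked by the crowded C6, so that proton transfer from the bromide and its elimination to a diene compete.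

Fallback, setting out from 30 and 18 and returning at 33 (Julia–Lythgoe olefination, then reduction):
- MnO2 oxidation of 30 to enal F12.
- Addition of lithiated 18 and trapping with Ac2O to the β-acetoxy sulfone F13.
- Na(Hg) gives the (E)-diene F14.
- Diimide (potassium azodicarboxylate, AcOH) reduces the disubstituted alkene and leaves the tetrasubstituted one, giving 33.

## Further compounds

F1 | step 10 | 1,3-dioxan-4-one analogue of 14 (ring oxygen inserted between the carbonyl carbon and the CMe2 carbon of 14; same configuration) | CC1(C)O[C@@]23CC[C@](C)(O[Si](CC)(CC)CC)[C@@H](CS(=O)(=O)c4ccccc4)[C@]2(C)C[C@H]3C(=O)O1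
F2 | step 10 | methyl 3-{(1S,2S,3S)-1,3-dimethyl-6-oxo-2-[(phenylsulfonyl)methyl]-3-[(triethylsilyl)oxy]cyclohexyl}propanoate | COC(=O)CC[C@@]1(C)[C@H](CS(=O)(=O)c2ccccc2)[C@@](C)(O[Si](CC)(CC)CC)CCC1=O
F3 | step 10 | methyl 3-{(1S,2S,3S,6S)-6-hydroxy-1,3-dimethyl-2-[(phenylsulfonyl)methyl]-3-[(triethylsilyl)oxy]cyclohexyl}propanoate | COC(=O)CC[C@@]1(C)[C@H](CS(=O)(=O)c2ccccc2)[C@@](C)(O[Si](CC)(CC)CC)CC[C@@H]1O
F4 | step 10 | 3-{(1S,2S,3S,6S)-6-hydroxy-1,3-dimethyl-2-[(phenylsulfonyl)methyl]-3-[(triethylsilyl)oxy]cyclohexyl}propanal | O=CCC[C@@]1(C)[C@H](CS(=O)(=O)c2ccccc2)[C@@](C)(O[Si](CC)(CC)CC)CC[C@@H]1O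
F5 | step 10 | (1S,2S,3S,4S)-2,4-dimethyl-2-(4-methylpent-3-en-1-yl)-3-[(phenylsulfonyl)methyl]-4-[(triethylsilyl)oxy]cyclohexan-1-ol | CC(C)=CCC[C@@]1(C)[C@H](CS(=O)(=O)c2ccccc2)[C@@](C)(O[Si](CC)(CC)CC)CC[C@@H]1O
F6 | step 10 | (1S,2S,3S,4S)-2-{2-[(2S)-3,3-dimethyloxiran-2-yl]ethyl}-2,4-dimethyl-3-[(phenylsulfonyl)methyl]-4-[(triethylsilyl)oxy]cyclohexan-1-ol | CC2(C)O[C@H]2CC[C@@]1(C)[C@H](CS(=O)(=O)c3ccccc3)[C@@](C)(O[Si](CC)(CC)CC)CC[C@@H]1O
F7 | step 9 | (4S,5S)-4,6-dimethyl-5-[(phenylsulfonyl)methyl]-4-[(triethylsilyl)oxy]hept-6-enoic acid | OC(=O)CC[C@](C)(O[Si](CC)(CC)CC)[C@@H](CS(=O)(=O)c1ccccc1)C(C)=C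
F8 | step 9 | 5-{(4S,5S)-4,6-dimethyl-5-[(phenylsulfonyl)methyl]-4-[(triethylsilyl)oxy]hept-6-enoyl}-2,2-dimethyl-1,3-dioxane-4,6-dione | CC1(C)OC(=O)C(C(=O)CC[C@](C)(O[Si](CC)(CC)CC)[C@@H](CS(=O)(=O)c2ccccc2)C(C)=C)C(=O)O1
F9 | step 9 | 6-{(3S,4S)-3,5-dimethyl-4-[(phenylsulfonyl)methyl]-3-[(triethylsilyl)oxy]hex-5-en-1-yl}-2,2-dimethyl-4H-1,3-dioxin-4-one | CC1(C)OC(CC[C@](C)(O[Si](CC)(CC)CC)[C@@H](CS(=O)(=O)c2ccccc2)C(C)=C)=CC(=O)O1
F10 | step 13 | 4,4-dimethylcyclohexa-2,5-dien-1-one | CC1(C)C=CC(=O)C=C1
F11 | step 13 | (4aR,8aS)-4,4,6-trimethyl-4a,5,8,8a-tetrahydronaphthalen-1(4H)-one | CC1=CC[C@@H]2C(=O)C=CC(C)(C)[C@@H]2C1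
F12 | step 24 | (3R,4aS,5S,8aR)-2,5,8,8-tetramethyl-3,5-bis[(triethylsilyl)oxy]-3,4,4a,5,6,7,8,8a-octahydronaphthalene-1-carbaldehyde | CC1=C(C=O)[C@@H]2[C@H](C[C@H]1O[Si](CC)(CC)CC)[C@@](C)(O[Si](CC)(CC)CC)CCC2(C)C
F13 | step 24 | β-acetoxy sulfone from 18 and F12 (acetoxy group on the carbon attached to the octahydronaphthalene, phenylsulfonyl group on the carbon attached to C6 of the benzoxepine; epimer mixture at both) | CC1=C(C(OC(C)=O)C([C@H]2[C@]3(C)CC[C@H](O[Si](CC)(CC)CC)C(C)(C)O[C@H]3CC[C@]2(C)O[Si](CC)(CC)CC)S(=O)(=O)c4ccccc4)[C@@H]2[C@H](C[C@H]1O[Si](CC)(CC)CC)[C@@](C)(O[Si](CC)(CC)CC)CCC2(C)C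
F14 | step 24 | (E)-1″,2″-didehydro analogue of 33 (E alkene in the linker, conjugated with the ring alkene) | CC1=C(/C=C/[C@H]2[C@]3(C)CC[C@H](O[Si](CC)(CC)CC)C(C)(C)O[C@H]3CC[C@]2(C)O[Si](CC)(CC)CC)[C@@H]2[C@H](C[C@H]1O[Si](CC)(CC)CC)[C@@](C)(O[Si](CC)(CC)CC)CCC2(C)C
A1 | alternative 1 | (3S,5aS,6S,7S,9aS)-6-{2-[(tert-butyldimethylsilyl)oxy]ethyl}-2,2,5a,7-tetramethyldecahydro-1-benzoxepine-3,7-diol | CC(C)(C)[Si](C)(C)OCC[C@H]1[C@]2(C)CC[C@H](O)C(C)(C)O[C@H]2CC[C@]1(C)O
A2 | alternative 2 | methyl 2-[(6S,7S)-6-ethenyl-7-methyl-8-oxo-1,4-dioxaspiro[4.5]decan-7-yl]acetate | C=C[C@H]1[C@](C)(CC(=O)OC)C(=O)CCC12OCCO2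
A3 | alternative 3 | (4aR,7R,8aS)-5-{[(4-methoxybenzyl)oxy]methyl}-4,4,6-trimethyl-7-[(triisopropylsilyl)oxy]-3,4,4a,7,8,8a-hexahydronaphthalen-1(2H)-one | CC1=C(COCc3ccc(OC)cc3)[C@@H]2[C@H](C[C@H]1O[Si](C(C)C)(C(C)C)C(C)C)C(=O)CCC2(C)C
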